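**Retrosynthetic overview**
1. Both rings, the C40 polyene and all three stereocentres (3R, 3'R, 6'R) are taken intact from natural lutein 1; no ring is formed and no C–C bond is made.
2. Key disconnection: the 3'-O–acyl bond, made first by catalyst-controlled, site-selective palmitoyl transfer from palmitic anhydride 2 (through acyl-catalyst ion pair 3) to the allylic 3'-OH, giving monoester 4.
3. Second disconnection: the 3-O–acyl bond, made from myristic anhydride 5 (through acylpyridinium 6) on the remaining 3-OH of 4, giving the target 7.
4. The two acylations are kept as separate steps because carboxylate/anhydride exchange in one pot would scramble C16 and C14 acyl groups between the two positions.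

Assumption: crystalline (all-E)-(3R,3'R,6'R)-lutein from marigold (sold in bulk, recrystallised once to lower its zeaxanthin content) counts as a cheap commercial starting material, as do the two fatty anhydrides.

**Step 1**
Reactants: 1 (3R,3'R,6'R)-lutein [(all-E)-β,ε-carotene-3,3'-diol]; 2 palmitic anhydride (hexadecanoic anhydride, 1.1 equiv)
Product: 4 lutein 3'-O-palmitate [(3R,3'R,6'R)-3-hydroxy-β,ε-caroten-3'-yl hexadecanoate; the allylic ε-ring hydroxyl is esterified and the β-ring 3-OH is free], via N-palmitoyl-(R)-benzotetramisolium palmitate 3 (not isolated)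
Conditions: (R)-BTM [(R)-2-phenyl-2,3-dihydroimidazo[2,1-b][1,3]benzothiazole, C15H12N2S] (10 mol%), iPr2NEt (1.2 equiv), Na2SO4, CHCl3 (amylene-stabilised, filtered through basic alumina, 0.01 M), 0 °C, Ar, dark, 12–24 h
Reagents that add atoms: none
Why: Proposed new method: catalyst-controlled site-selective acyl transfer onto a carotenoid diol, in which (R)-BTM is acylated by 2 to the N-palmitoyl isothiouronium ion pair 3, whose flat cationic amidinium face stacks on the C4'=C5' π bond next to the 3'R carbinol (cation–π recognition, the same spatial arrangement as in (R)-1-arylalkanols, with the alkene in place of the aryl group and C2'H2 in place of the alkyl group), so the palmitoyl group should be delivered to the allylic 3'-OH much faster than to the 3-OH, whose carbinol carbon carries no π substituent, while uncatalysed background acylation is negligible at 0 °C; only the acyl C–O bond forms, so C3', C6' and C3 are untouched; the closest known reaction type is the isothiourea-catalysed kinetic resolution of secondary benzylic and allylic alcohols, here moved from enantiomer selection to site selection between two secondary hydroxyls of a polyene diol.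

Practical points for step 1:
- The matched catalyst enantiomer is assigned by analogy with the benzylic series; a control run with (S)-BTM settles it, and both enantiomers are sold.
- Stop at about 95 % conversion of 1 (HPLC). Unreacted 1, residual zeaxanthin (no allylic OH, so it should remain a diol) and any dipalmitate are removed on Et3N-deactivated silica.
- Site of acylation is read from 1H NMR: H-3' should move from about 4.25 to about 5.3 ppm while H-3 stays near 4.0 ppm.
- 4 must be freed of palmitic acid (NaHCO3 wash, chromatography) before step 2.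

**Step 2**
Reactants: 4 lutein 3'-O-palmitate; 5 myristic anhydride (tetradecanoic anhydride, 1.5 equiv)
Product: 7 (3R,3'R,6'R)-lutein 3-O-myristate 3'-O-palmitate [(3R,3'R,6'R)-3-(tetradecanoyloxy)-β,ε-caroten-3'-yl hexadecanoate, CNP0230054.1], via N-myristoyl-4-(dimethylamino)pyridinium myristate 6 (not isolated)
Conditions: DMAP [4-(dimethylamino)pyridine, C7H10N2] (10 mol%), Et3N (2 equiv), CH2Cl2, 0 °C → rt, Ar, dark, 3 h; NaHCO3 wash, Et3N-deactivated silica, crystallisation from acetone at −20 °C
Reagents that add atoms: none
Why: DMAP-catalysed esterification (nucleophilic acyl transfer through acylpyridinium 6) of the only free hydroxyl; the C3–O bond is not broken, so 3R is retained, and the cold, basic, non-ionising conditions leave the allylic 3'-palmitate and the all-E polyene intact.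

**Compound list**
1 | (3R,3'R,6'R)-lutein, (all-E)-β,ε-carotene-3,3'-diol | O[C@H]1C=C(C)[C@H](/C=C/C(C)=C/C=C/C(C)=C/C=C/C=C(C)/C=C/C=C(C)/C=C/C2=C(C)C[C@@H](O)CC2(C)C)C(C)(C)C1 | starting material
2 | palmitic anhydride (hexadecanoic anhydride) | CCCCCCCCCCCCCCCC(=O)OC(=O)CCCCCCCCCCCCCCC | starting material
3 | N-palmitoyl-(R)-benzotetramisolium palmitate [(R)-BTM acylated at the imine nitrogen N1, palmitate counter-ion] | CCCCCCCCCCCCCCCC(=O)[N+]1=C2Sc3ccccc3N2C[C@H]1c1ccccc1.CCCCCCCCCCCCCCCC(=O)[O-] | intermediate
4 | lutein 3'-O-palmitate, (3R,3'R,6'R)-3-hydroxy-β,ε-caroten-3'-yl hexadecanoate | CCCCCCCCCCCCCCCC(=O)O[C@H]1C=C(C)[C@H](/C=C/C(C)=C/C=C/C(C)=C/C=C/C=C(C)/C=C/C=C(C)/C=C/C2=C(C)C[C@@H](O)CC2(C)C)C(C)(C)C1 | intermediate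
5 | myristic anhydride (tetradecanoic anhydride) | CCCCCCCCCCCCCC(=O)OC(=O)CCCCCCCCCCCCC | starting material
6 | N-myristoyl-4-(dimethylamino)pyridinium myristate | CCCCCCCCCCCCCC(=O)[n+]1ccc(N(C)C)cc1.CCCCCCCCCCCCCC(=O)[O-] | intermediate
7 | (3R,3'R,6'R)-lutein 3-O-myristate 3'-O-palmitate (CNP0230054.1) | CCCCCCCCCCCCCCCC(=O)O[C@H]1C=C(C)[C@H](/C=C/C(C)=C/C=C/C(C)=C/C=C/C=C(C)/C=C/C=C(C)/C=C/C2=C(C)C[C@@H](OC(=O)CCCCCCCCCCCCC)CC2(C)C)C(C)(C)C1 | target

**Step count and risk**
Total step count: 2. Longest linear sequence: 2 steps (1 → 4 → 7). The route has only two steps, so both are ranked, the riskier first; there is no third step.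

Risk 1, step 1 (the proposed new step). The site selectivity may be too low, giving the 3-O-regioisomer and dipalmitate; any regioisomer carried into step 2 would end as the inseparable 3-O-palmitate 3'-O-myristate isomer of 7. The fallback uses known chemistry only, sets out from 1 and comes back to the route at 4. Lutein 1 is mono-acylated without site control (2, 1.0 equiv, DMAP, Et3N, CH2Cl2/THF, 0 °C) to a mixture of 4, its regioisomer lutein 3-O-palmitate F1, lutein dipalmitate F2 and recovered 1. Silica removes the non-polar F2 and the polar 1, which is reused. The mixed monoester fraction is then stirred with activated MnO2 in CH2Cl2 at rt, the known allylic oxidation of the lutein 3'-OH. Only F1 has a free allylic hydroxyl and is converted to the enone (3R,6'R)-3-palmitoyloxy-β,ε-caroten-3'-one F3. Compound 4, whose free hydroxyl is not allylic, is unchanged and now separates easily on silica as the only hydroxy ester.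

Risk 2, step 2. Prolonged exposure to DMAP, base and carboxylate could cause acyl exchange at the allylic 3'-ester or E/Z isomerisation, and the resulting C16/C16 or C14/C14 diesters cannot be removed on silica. The fallback changes from chemical to biocatalytic acyl transfer, sets out from 4 and comes back at 7. Compound 4 is treated with vinyl myristate (3 equiv) and Candida antarctica lipase B immobilised on acrylic resin in dry toluene at 40 °C in the dark, with acetaldehyde leaving as the only co-product. The medium is neutral and base-free, and the run is monitored on a C30 HPLC column for any acyl exchange at C3'. This fallback makes no new compound F0.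

**Further compounds**
F1 | step 1 | lutein 3-O-palmitate, (3R,3'R,6'R)-3'-hydroxy-β,ε-caroten-3-yl hexadecanoate | O[C@H]1C=C(C)[C@H](/C=C/C(C)=C/C=C/C(C)=C/C=C/C=C(C)/C=C/C=C(C)/C=C/C2=C(C)C[C@@H](OC(=O)CCCCCCCCCCCCCCC)CC2(C)C)C(C)(C)C1
F2 | step 1 | lutein dipalmitate, (3R,3'R,6'R)-β,ε-carotene-3,3'-diyl dihexadecanoate | CCCCCCCCCCCCCCCC(=O)O[C@H]1C=C(C)[C@H](/C=C/C(C)=C/C=C/C(C)=C/C=C/C=C(C)/C=C/C=C(C)/C=C/C2=C(C)C[C@@H](OC(=O)CCCCCCCCCCCCCCC)CC2(C)C)C(C)(C)C1
F3 | step 1 | (3R,6'R)-3-palmitoyloxy-β,ε-caroten-3'-one | O=C1C=C(C)[C@H](/C=C/C(C)=C/C=C/C(C)=C/C=C/C=C(C)/C=C/C=C(C)/C=C/C2=C(C)C[C@@H](OC(=O)CCCCCCCCCCCCCCC)CC2(C)C)C(C)(C)C1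
F0 | step 2 | none | none
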